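**Retrosynthetic overview**
1. Clusiaphenone B ⇒ retro double aromatic Claisen ([3,3], allyl inversion). Both C-prenyl groups start as O-(1,1-dimethylallyl) groups on the 2- and 4-oxygens of the benzophenone.
2. Key disconnection: the two aryl O–C(tertiary allyl) bonds ⇒ 2,4,6-trihydroxybenzophenone plus two π-prenyl cation equivalents (methyl 2-methylbut-3-en-2-yl carbonate, zerovalent palladium).
3. 2,4,6-Trihydroxybenzophenone ⇒ phloroglucinol + benzoyl chloride (Friedel–Crafts). The carbonate ⇒ 2-methylbut-3-en-2-ol + methyl chloroformate.
4. No ring is formed, since both benzene rings are bought intact. The bond order is aryl–C(=O) first, then two C–O bonds, then O-to-C transfer.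

Assumption: the target has no stereocentre and no E/Z-isomeric alkene (each alkene ends in CMe2). It is therefore achiral, there is no enantiomer to select, and the route makes the compound exactly as drawn.

Position numbers below count the benzoyl-bearing ring carbon as C1.

Step 1
Reactants: 1 phloroglucinol (benzene-1,3,5-triol, anhydrous); 2 benzoyl chloride
Product: 3 2,4,6-trihydroxybenzophenone
Conditions: AlCl3 (4 equiv), PhNO2, 65 °C, 3 h; then ice, 1 M HCl
Reagents that add atoms: none
Why: Friedel–Crafts acylation, in which the acylium ion from 2 and AlCl3 attacks the very electron-rich ring of 1 and the ketone formed is held as a deactivated aluminium chelate, so the reaction stops after one acylation; no stereocentre is formed.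

Step 2
Reactants: 4 2-methylbut-3-en-2-ol; 5 methyl chloroformate
Product: 7 methyl 2-methylbut-3-en-2-yl carbonate, via lithium 2-methylbut-3-en-2-olate 6 (not isolated)
Conditions: n-BuLi (1.05 equiv), THF, −78 to 0 °C; then 5 (1.2 equiv), 0 °C to rt; distil
Reagents that add atoms: none
Why: Acylation of a lithium alkoxide by a chloroformate (carbonate ester formation), where full deprotonation makes the hindered tertiary oxygen nucleophilic enough to react cleanly at low temperature without ionising the allylic C–O bond; no stereocentre is formed.

Step 3
Reactants: 3 2,4,6-trihydroxybenzophenone; 7 methyl 2-methylbut-3-en-2-yl carbonate (2.2 equiv)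
Product: 11 clusiaphenone B, via 4-O-(1,1-dimethylallyl) monoether 8 (not isolated), via 2,4-bis-O-(1,1-dimethylallyl) ether 9 (not isolated), via 3-prenyl-4-O-(1,1-dimethylallyl) ether 10 (not isolated)
Conditions: Pd(PPh3)4 (5 mol %), THF, Ar, 0 °C, 45 min; short SiO2 plug (1% Et3N) to strip Pd, solvent swap; degassed DMF, 120 °C, 2 h
Reagents that add atoms: none
Why: Proposed new method: a site-selective twofold decarboxylative O-tert-prenylation of an unprotected acylphloroglucinol, followed in the same operation by twofold O-to-C transfer; zerovalent palladium ionises 7 to a cationic divalent palladium 1,1-dimethyl-π-allyl complex, CO2 and methoxide, the methoxide removes the most acidic free phenol proton (4-OH first, then one of the 2/6-OH groups, while the last OH stays locked in the hydrogen bond to the ketone and is shielded from a tertiary electrophile), and the aryloxide, always paired one-to-one with the allyl cation in THF at 0 °C, collapses through oxygen onto the more cationic tertiary terminus as the kinetic outcome, whereas attack through ring carbon costs aromaticity and is a slower thermodynamic channel that is shut off by removing the palladium before heating; at 120 °C each 1,1-dimethylallyl aryl ether undergoes an aromatic Claisen [3,3] shift with allyl inversion to a normal prenyl group, the ether next to the benzoyl group being pushed towards C3 and, once C3 is filled, the 4-ether towards the only free ortho carbon C5 (also the carbon favoured by the bond fixation of the chelated 6-OH), and re-aromatisation makes each shift irreversible; the closest known reaction types are the Tsuji–Trost O-allylation (O-reverse prenylation) of simple phenols with tertiary allylic carbonates and the aromatic Claisen rearrangement, neither shown on a free acylphloroglucinol, where palladium normally gives C-allylation; no stereocentre is formed.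

**Compound list**
1 | phloroglucinol (benzene-1,3,5-triol), achiral | Oc1cc(O)cc(O)c1 | starting material
2 | benzoyl chloride | O=C(Cl)c1ccccc1 | starting material
3 | 2,4,6-trihydroxybenzophenone, phenyl(2,4,6-trihydroxyphenyl)methanone, achiral | O=C(c1ccccc1)c1c(O)cc(O)cc1O | intermediate
4 | 2-methylbut-3-en-2-ol | CC(C)(O)C=C | starting material
5 | methyl chloroformate | COC(=O)Cl | starting material
6 | lithium 2-methylbut-3-en-2-olate | [Li+].[O-]C(C)(C)C=C | intermediate
7 | methyl 2-methylbut-3-en-2-yl carbonate | COC(=O)OC(C)(C)C=C | intermediate
8 | [2,6-dihydroxy-4-(2-methylbut-3-en-2-yloxy)phenyl](phenyl)methanone, achiral | O=C(c1ccccc1)c1c(O)cc(OC(C)(C)C=C)cc1O | intermediate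
9 | [2-hydroxy-4,6-bis(2-methylbut-3-en-2-yloxy)phenyl](phenyl)methanone, achiral | O=C(c1ccccc1)c1c(O)cc(OC(C)(C)C=C)cc1OC(C)(C)C=C | intermediate
10 | [2,6-dihydroxy-3-(3-methylbut-2-en-1-yl)-4-(2-methylbut-3-en-2-yloxy)phenyl](phenyl)methanone, achiral | O=C(c1ccccc1)c1c(O)cc(OC(C)(C)C=C)c(CC=C(C)C)c1O | intermediate
11 | clusiaphenone B, [2,4,6-trihydroxy-3,5-bis(3-methylbut-2-en-1-yl)phenyl](phenyl)methanone, achiral | CC(C)=CCc1c(O)c(CC=C(C)C)c(O)c(C(=O)c2ccccc2)c1O | target

**Totals**
Total step count: 3.
Longest linear sequence: 2 steps (1 → 3 → 11, or 4 → 7 → 11).

**Steps most likely to fail**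

Step 3 (the proposed new step).
- Risks in the palladium stage: ring C-prenylation or dearomatisation, drift to the linear O-prenyl ether by re-ionisation of the vinylogous-ester-like 4-ether, and over-alkylation to the tris-ether.
- Risks in the thermal stage: delivery from the 4-oxygen to C3 before the 2-ether has moved, and loss of isoprene.
- Fallback (known chemistry, sets out from 3, comes back at 9): 3 is etherified with 3-chloro-3-methylbut-1-yne (2.5 equiv), K2CO3, KI and catalytic CuI in refluxing acetone. This is a copper-assisted propargylic substitution rather than π-allyl chemistry, and it gives [2-hydroxy-4,6-bis(2-methylbut-3-yn-2-yloxy)phenyl](phenyl)methanone F1. Semi-hydrogenation of both alkynes (H2, 1 atm, Pd/CaCO3 poisoned with Pb(OAc)2, quinoline, EtOAc) gives 9. Here 9 is isolated and purified, then heated in DMF as in the second stage of step 3.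

Step 1.
- Risks: poor solubility of the aluminium phenoxides, some second acylation, and tedious removal of PhNO2.
- Fallback (sets out from 1, comes back at 3): a Hoesch reaction instead of an acid chloride acylation. Compound 1 and benzonitrile are treated with catalytic ZnCl2 and dry HCl gas in Et2O at 0 °C, which precipitates (2,4,6-trihydroxyphenyl)(phenyl)methaniminium chloride F2. A second acylation cannot occur on this cationic solid. Boiling F2 in water hydrolyses it to 3.

Step 2.
- Risks: the tertiary allylic carbonate is volatile and can ionise or eliminate during distillation.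
- Fallback (sets out from 5, comes back at 8): the donor is changed to its primary regioisomer. Commercial 3-methylbut-2-en-1-ol is acylated with 5 (pyridine, CH2Cl2, 0 °C) to give the robust methyl 3-methylbut-2-en-1-yl carbonate F3. With Pd(PPh3)4, F3 ionises to the same 1,1-dimethyl-π-allyl palladium cation as 7. It can therefore replace 7 in step 3, giving 8 and then 9 by the same kinetic attack of oxygen at the tertiary terminus.

**Further compounds**
F1 | step 3 | [2-hydroxy-4,6-bis(2-methylbut-3-yn-2-yloxy)phenyl](phenyl)methanone | O=C(c1ccccc1)c1c(O)cc(OC(C)(C)C#C)cc1OC(C)(C)C#C
F2 | step 1 | (2,4,6-trihydroxyphenyl)(phenyl)methaniminium chloride | [Cl-].[NH2+]=C(c1ccccc1)c1c(O)cc(O)cc1O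
F3 | step 2 | methyl 3-methylbut-2-en-1-yl carbonate | COC(=O)OCC=C(C)C
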